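**Assumption:** the recombinant α-longipinene synthase of step 3 is taken to release the (1R,2S,7R,8R) enantiomer (dextrorotatory α-longipinene), which has the ring-fusion configuration of the target; a synthase of the other series would be replaced.

## Structural features

The target is a longipinane sesquiterpenoid. In longipinane numbering, a cyclobutane (C4, C5, C11, C10) is bridged across one diagonal by the enone unit C1(=O)–C2=C3(Me) between C11 and C4, and across the other diagonal, on the opposite face, by C6(Me)2–C7–C8–C9 between C5 and C10. The four ring-fusion stereocentres C4, C5, C10 (quaternary, methyl-bearing) and C11 are contiguous and make up the cyclobutane. C7, C8 and C9 form a second contiguous triad: O7 is trans to O8, O8 is cis to O9, C7 sits next to quaternary C6 and C9 next to quaternary C10. Fragile groups are the two angelates (Z to E isomerization to tiglates, acyl migration between the cis oxygens O8 and O9), the strained pinene-type core (cationic 1,2-shifts under acid) and the enone with its acidic γ-methyl group. The real difficulty is double. First, the strained tricyclic core. Second, the C7–C9 trimethylene unit has no neighbouring functional group, and its two faces are almost mirror images of each other locally (only the distant C1 carbonyl versus the C3 methyl distinguishes them), so substrate control cannot place the first oxygen. In addition, O9 must stay free while the equally hindered O7 is acylated, so a late selective esterification of a free triol is not credible. The key step uses the fact that the fifteen skeletal carbons are one head-to-tail farnesyl chain: bonds C5–C6, C5–C11 and C4–C10 fold it into the cycloheptane, cyclohexene and cyclobutane, and the final cation on C3 becomes the C2=C3 alkene that later carries the enone.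

## Logic of the disconnections

17 to 16: the O–H bond at C9 is traced back to an O–Si bond. O7 and O9 are both neopentyl-type carbinols and an acylating agent would not tell them apart, so O9 is kept masked until both esters are in place. The demand is a silicon removal that neither moves the C8 acyl group to the cis O9 nor isomerizes the Z alkenes.

16 to 14 and 13: the ester C–O bond at O7 is cut. With O9 masked, the C7 hydroxyl is the only free one, so no selectivity is needed. The demand is acylation of a hindered secondary alcohol with retention of the Z geometry of 13.

14 to 12 and 13: the C8–O bond is cut, which folds the trans C7/C8 oxygens into a cis oxirane. One SN2 event then gives the trans 7,8 relation and, because the oxirane lies anti to the C9 oxygen, the cis 8,9 relation; it also brings in the first side chain without an acylation step. The demand is attack at C8 and not at neopentyl C7, with no cationic character at C7 (risk of methyl or ring-bond shift from C6).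

12 to 11 to 10: the two oxirane C–O bonds and then the O–Si bond are removed, leaving an allylic carbinol. The C9 substituent is the only element that differentiates the faces of the C7=C8 alkene, so it is made bulky before oxygen transfer. The demand is delivery anti to the silyl ether and no reaction at the electron-poor C2=C3 bond.

10 to 8 to 6: the C7=C8 π bond is traced to two C–H bonds, with the C9 oxygen serving as anchor for a silicon tether. A detour through a C9 ketone would erase the one stereocentre that a catalyst pocket can place and would then require a hydride to choose between two enone carbonyls; the tether avoids both. The demand is hydrogen abstraction at C7 or C8 only, elimination away from C9, and an untouched C9–O bond.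

6 to 5: the C9–O bond is cut to a C–H bond. No functional group lies within reach, so only a shaped active site can choose C9 and one of its two nearly equivalent faces. The gain is removal of all seven-ring oxygenation; the demand is site selectivity against C7, C8 and the γ-methyl, and oxygen delivery on the face turned toward C11.

5 to 4: the C1=O bond is cut to CH2. The cyclization ends with the C2=C3 alkene, which activates exactly C1. Placing the carbonyl before the hydroxylation also removes the allylic C–H bonds as competitors. The demand is attack at the ring CH2 and not at the methyl or the bridgehead, without skeletal rearrangement.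

4 to 3: the bonds C5–C6, C5–C11 and C4–C10 are cut. Three rings and four contiguous stereocentres unfold into an acyclic, achiral C15 chain with all carbons already in place. The demand is a catalyst that holds one chain fold, channels the cation through three closures in order and quenches it at once.

3 to 2 to 1: the C–O–P bond and then the C–Cl bond are cut, back to the commercial alcohol. Passing through the chloride avoids the mono-, di- and triphosphate mixtures of direct phosphorylation. The demand is substitution at the primary allylic carbon without allylic transposition or loss of the 2E geometry. 13 is commercial.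

## Other disconnections considered

Alternative 1: The cut is the C5–C11 bond, made last by a semipinacol shift. In the forward sense the precursor of A1 (a bicyclo[2.2.1]heptene with a free bridgehead hydroxyl and an endo sulfonate on the adjacent carbon) would be deprotonated. The one-carbon bridge would migrate from the carbinol carbon to the sulfonate carbon, so that the cyclobutane and the conjugated C1 ketone appear together in A1.
- In its favour: ordinary solution chemistry, a clear stereoelectronic rule (migrating bond antiperiplanar to the leaving group), and C7–C9 oxygens that are in place and partly differentiated before the skeleton is complete.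
- Against it here: the precursor, with a quaternary methyl centre, a gem-dimethyl group and three oxygenated stereocentres on a ring annulated to the norbornene, needs a long stereocontrolled build. Grob-type fragmentation competes with the shift, and A1 still leaves O8 and O9 (joint acetonide) to be told apart.
- Comparison: on structure, Alternative 1 is the better plan for the oxygen pattern, since it needs no C–H oxidation and has no face problem. On mechanism it is the better plan in being independent of an enzyme. On reaching the enone the two are equal. On step economy the chosen plan should be far shorter, because it forms three rings and four stereocentres in one step.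

Alternative 2: The cuts are C5–C11 and C4–C10, made together by an intramolecular crossed ketene–alkene cycloaddition. The acid chloride precursor of A2 would be dehydrohalogenated with NEt3; the ketene carbonyl carbon would bond to the alkene CH and its α-carbon to the alkene C(Me), giving A2.
- In its favour: two ring bonds and the quaternary C10 in one concerted step, a well-known entry to bicyclo[3.1.1]heptanones, and a C9 stereocentre that comes from a simple chiral building block.
- Against it here: A2 lacks C6, its methyls and C7. These would have to be added at the hindered cyclobutanone carbonyl, followed by ring closure and removal of the resulting oxygen at C5. The exocyclic methylene must also be moved into the ring and C1 oxidized, and the facial sense of the cycloaddition relative to the acyclic C9 centre is uncertain.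
- Comparison: on structure, Alternative 2 is the better plan for C9, which needs no hydroxylation, and the equal of the chosen plan for the late C7/C8 chemistry, which would start from the same kind of C7=C8 alkene next to a protected O9. On mechanism it is a predictable pericyclic step against an enzyme-held cation cascade. On step economy the chosen plan should win clearly because of the post-cycloaddition repair work.

Alternative 3: The cut is the C4–C5 bond. Irradiation of the ketone precursor of A3 would lead to abstraction of the allylic hydrogen at C4 by the excited C5 carbonyl, and the 1,4-biradical would couple to give A3.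
- In its favour: the precursor is an unstrained fused six–seven bicycle, strain is introduced only in the last C–C bond formation, and the step needs no reagent. A3 also carries O7 next to a C8=C9 alkene, so a cis-dihydroxylation anti to O7 would give the 7,8-trans/8,9-cis triad directly.
- Against it here: A3 has a tertiary hydroxyl at C5 that the target lacks, and its removal at a cyclobutane bridge carbon is hard. Fragmentation of the biradical and coupling at the other allyl terminus compete, C1 still needs oxidation, and O8 and O9 would again need to be told apart.
- Comparison: on structure, Alternative 3 is the better plan for the triol triad, because the dihydroxylation is simpler than the oxirane opening used here. On mechanism it is the equal in forming the strained ring late and in one step, but it has more competing channels. On step economy the chosen plan should be shorter, since it needs no deoxygenation and builds the whole skeleton at once.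

Key step: step 3

## Route

**Step 1**
Reactants: 1 (2E,6E)-farnesol
Product: 2 (2E,6E)-farnesyl chloride
Conditions: NCS, Me2S, CH2Cl2, −40 to 0 °C
Reagents that add atoms: N-chlorosuccinimide, O=C1CCC(=O)N1Cl
Why: Corey–Kim chlorination; chloride displaces the alkoxysulfonium group at the primary carbon by SN2, so the 2E geometry is kept and no allylic transposition is expected.

**Step 2**
Reactants: 2 (2E,6E)-farnesyl chloride
Product: 3 (2E,6E)-farnesyl diphosphate
Conditions: (Bu4N)3HP2O7, MeCN, rt; work-up by cation exchange to the ammonium form (aq. NH4HCO3/iPrOH) and cellulose chromatography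
Reagents that add atoms: tris(tetrabutylammonium) hydrogen diphosphate, CCCC[N+](CCCC)(CCCC)CCCC.CCCC[N+](CCCC)(CCCC)CCCC.CCCC[N+](CCCC)(CCCC)CCCC.OP(=O)([O-])OP(=O)([O-])[O-]
Why: SN2 displacement of a primary allylic chloride by the soluble diphosphate anion, the standard preparation of allylic diphosphates; it should give the diphosphate only, with the chain geometry unchanged.

**Step 3**
Reactants: 3 (2E,6E)-farnesyl diphosphate
Product: 4 (+)-α-longipinene
Conditions: recombinant (+)-α-longipinene synthase (conifer-type enzyme expressed in E. coli), MgCl2 (10 mM), HEPES buffer pH 7.5, dithiothreitol, 30 °C, pentane overlay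
Reagents that add atoms: none
Why: Mg2+-assisted ionization of 3 and return of diphosphate to C3 (nerolidyl isomer) allow the cisoid allyl cation, whose C1 is attacked by the distal alkene to close the 11-membered ring (farnesyl C1–C11, the C5–C6 bond of 4), a macrocyclization in which both alkene carbons end inside the ring; a 1,3-hydride shift then gives an allyl cation. The central alkene attacks this allyl cation in a 6-exo closure (farnesyl C1–C6, the C5–C11 bond of 4) to give a tertiary himachalyl-type cation. That cation adds to the last alkene at its less substituted carbon in a 4-exo Markovnikov closure of the cyclobutane (farnesyl C2–C7, the C4–C10 bond of 4), as the pinyl cation forms in monoterpene biosynthesis, and loss of a proton from the adjacent CH2 gives the C2=C3 alkene. The closest known reaction type is the cationic polyene cyclization of allyl diphosphates by terpene synthases, here the known conversion of farnesyl diphosphate into longipinene-type hydrocarbons. All four stereocentres (C4, C5, C10, C11) are set by the single chain fold that the active site enforces, the 2E,6E geometry of 3 fixing their relative and the protein their absolute configuration. The step needs selectivity for cyclobutane closure over the alternative bond to farnesyl C3 and over early proton loss (longifolene and himachalene channels), and immediate quenching of the strained cation. The substrate contributes the methyl groups that make the second and third closures end at tertiary cations; the pocket and its base supply the rest.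

**Step 4**
Reactants: 4 (+)-α-longipinene
Product: 5 (4R,5S,10R,11R)-longipin-2-en-1-one
Conditions: CrO3, 3,5-dimethylpyrazole, CH2Cl2, −20 °C
Reagents that add atoms: chromium trioxide, O=[Cr](=O)=O
Why: allylic oxidation of a trisubstituted cyclic alkene to the enone by the hexavalent chromium–pyrazole complex, the longipinene counterpart of the pinene-to-verbenone oxidation; the ring CH2 (C1) should react and not the bridgehead C4–H, which cannot give a planar allyl system, or the methyl group, and no stereocentre is touched.

**Step 5**
Reactants: 5 (4R,5S,10R,11R)-longipin-2-en-1-one
Product: 6 (4R,5S,9R,10R,11R)-9-hydroxylongipin-2-en-1-one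
Conditions: engineered P450-BM3 (CYP102A1) variant selected from an active-site library, NADP+ (cat.), D-glucose, glucose dehydrogenase, air, K2HPO4/KH2PO4 buffer pH 8.0, 2% DMSO, 25 °C
Reagents that add atoms: dioxygen, O=O
Why: P450-catalysed hydroxylation of an unactivated methylene group of a terpenoid enone (hydrogen abstraction and oxygen rebound with retention), a reaction type known for steroidal and terpenoid ketones; the enone deactivates nearby C–H bonds, and the pocket of the selected variant, not the substrate, should choose C9 and the hydrogen on the face turned toward C11, which sets the C9 stereocentre.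

**Step 6**
Reactants: 6 (4R,5S,9R,10R,11R)-9-hydroxylongipin-2-en-1-one
Product: 8 (4R,5S,9R,10R,11R)-9-[(iodomethyl)dimethylsilyloxy]longipin-2-en-1-one, via bromomethylsilyl ether 7 (not isolated)
Conditions: BrCH2SiMe2Cl, imidazole, CH2Cl2, 0 °C; concentrate; NaI, acetone, rt
Reagents that add atoms: (bromomethyl)chlorodimethylsilane, C[Si](C)(Cl)CBr; sodium iodide, [Na+].[I-]
Why: silylation of the secondary alcohol by an unhindered chlorosilane followed by Finkelstein exchange at the α-silyl carbon; the C9–O bond is not involved, so the configuration is kept.

**Step 7**
Reactants: 8 (4R,5S,9R,10R,11R)-9-[(iodomethyl)dimethylsilyloxy]longipin-2-en-1-one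
Product: 10 (4R,5S,9R,10R,11R)-9-hydroxylongipina-2,7-dien-1-one, via trimethylsilyl ether 9 (not isolated)
Conditions: Pd(OAc)2 (10 mol %), 1-(di-tert-butylphosphino)-1′-(diphenylphosphino)ferrocene (20 mol %), Cs2CO3, benzene, blue LED (450 nm), rt; then K2CO3 (cat.), MeOH, 0 °C
Reagents that add atoms: none
Why: silicon-tethered photoinduced palladium-catalysed remote desaturation of an aliphatic alcohol: photoexcited zerovalent palladium reduces the C–I bond to a silylmethyl radical that abstracts hydrogen from C8 or C7 (1,5- or 1,6-hydrogen atom transfer), and recombination with palladium and β-hydride elimination give the C7=C8 alkene, the only one possible from C7 because C6 has no hydrogen (the one competing path, elimination toward C9, would give a silyl enol ether); methanolysis frees the carbinol, and since the C9–O bond is never broken the enzyme-set configuration is retained.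

**Step 8**
Reactants: 10 (4R,5S,9R,10R,11R)-9-hydroxylongipina-2,7-dien-1-one
Product: 11 (4R,5S,9R,10R,11R)-9-(tert-butyldimethylsilyloxy)longipina-2,7-dien-1-one
Conditions: TBSOTf, 2,6-lutidine, CH2Cl2, −78 to 0 °C
Reagents that add atoms: tert-butyldimethylsilyl triflate, CC(C)(C)[Si](C)(C)OS(=O)(=O)C(F)(F)F
Why: silyl ether formation at a hindered secondary alcohol with the silyl triflate; the group masks O9 to the end and makes the C9 substituent large enough to control the next step.

**Step 9**
Reactants: 11 (4R,5S,9R,10R,11R)-9-(tert-butyldimethylsilyloxy)longipina-2,7-dien-1-one
Product: 12 (4R,5S,7S,8S,9S,10R,11R)-9-(tert-butyldimethylsilyloxy)-7,8-epoxylongipin-2-en-1-one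
Conditions: dimethyldioxirane (acetone solution), CH2Cl2, 0 °C
Reagents that add atoms: dimethyldioxirane, CC1(C)OO1
Why: neutral dioxirane epoxidation of the isolated cis alkene, the electron-poor C2=C3 bond being left alone; the two alkene faces differ only in the C9 silyloxy group (one C6 methyl lies on each), so oxygen should arrive anti to it and set C7 and C8.

**Step 10**
Reactants: 12 (4R,5S,7S,8S,9S,10R,11R)-9-(tert-butyldimethylsilyloxy)-7,8-epoxylongipin-2-en-1-one; 13 angelic acid
Product: 14 (4R,5S,7S,8R,9S,10R,11R)-8-angeloyloxy-9-(tert-butyldimethylsilyloxy)-7-hydroxylongipin-2-en-1-one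
Conditions: 13 (3 equiv), Cs2CO3 (0.3 equiv), DMF, 80 °C
Reagents that add atoms: none
Why: SN2 opening of an epoxide by a cesium carboxylate in the acid-buffered medium; attack should occur at C8, the non-neopentyl carbon, with inversion, which places O8 cis to O9 and trans to the C7 hydroxyl and so sets the final C8 configuration, while the absence of acid avoids cationic character at C7.

**Step 11**
Reactants: 14 (4R,5S,7S,8R,9S,10R,11R)-8-angeloyloxy-9-(tert-butyldimethylsilyloxy)-7-hydroxylongipin-2-en-1-one; 13 angelic acid
Product: 16 (4R,5S,7S,8R,9S,10R,11R)-7,8-bis(angeloyloxy)-9-(tert-butyldimethylsilyloxy)longipin-2-en-1-one, via mixed anhydride 15 (not isolated)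
Conditions: 13, 2,4,6-trichlorobenzoyl chloride, Et3N, toluene, rt; then 14, DMAP, toluene, 80 °C
Reagents that add atoms: none
Why: Yamaguchi esterification, the usual way to angeloylate hindered secondary alcohols without Z to E isomerization; the C7 hydroxyl is the only free one, so no site selectivity is required and no stereocentre changes.

**Step 12**
Reactants: 16 (4R,5S,7S,8R,9S,10R,11R)-7,8-bis(angeloyloxy)-9-(tert-butyldimethylsilyloxy)longipin-2-en-1-one
Product: 17 (4R,5S,7S,8S,9S,10R,11R)-7,8-bis(angeloyloxy)-9-hydroxylongipin-2-en-1-one
Conditions: HF·pyridine, pyridine, THF, 0 °C to rt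
Reagents that add atoms: none
Why: fluoride cleavage of the silyl ether under buffered, weakly acidic conditions, chosen so that neither base-induced O8 to O9 acyl migration nor isomerization of the angelates is expected.

## Compound list

1 | (2E,6E)-farnesol | CC(C)=CCC/C(C)=C/CC/C(C)=C/CO | starting material
2 | (2E,6E)-farnesyl chloride | CC(C)=CCC/C(C)=C/CC/C(C)=C/CCl | intermediate
3 | (2E,6E)-farnesyl diphosphate (handled as the triammonium salt) | CC(C)=CCC/C(C)=C/CC/C(C)=C/COP(=O)(O)OP(=O)(O)O | intermediate
4 | (+)-α-longipinene, (4R,5R,10S,11R)-longipin-2-ene, (1R,2S,7R,8R)-2,6,6,9-tetramethyltricyclo[5.4.0.0(2,8)]undec-9-ene | C1CC(C)(C)[C@@H]2[C@H]3CC=C(C)[C@@H]2[C@@]3(C)C1 | intermediate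
5 | (4R,5S,10R,11R)-longipin-2-en-1-one | C1CC(C)(C)[C@@H]2[C@H]3C(=O)C=C(C)[C@@H]2[C@@]3(C)C1 | intermediate
6 | (4R,5S,9R,10R,11R)-9-hydroxylongipin-2-en-1-one | C1CC(C)(C)[C@@H]2[C@H]3C(=O)C=C(C)[C@@H]2[C@@]3(C)[C@@H]1O | intermediate
7 | (4R,5S,9R,10R,11R)-9-[(bromomethyl)dimethylsilyloxy]longipin-2-en-1-one | C1CC(C)(C)[C@@H]2[C@H]3C(=O)C=C(C)[C@@H]2[C@@]3(C)[C@@H]1O[Si](C)(C)CBr | intermediate
8 | (4R,5S,9R,10R,11R)-9-[(iodomethyl)dimethylsilyloxy]longipin-2-en-1-one | C1CC(C)(C)[C@@H]2[C@H]3C(=O)C=C(C)[C@@H]2[C@@]3(C)[C@@H]1O[Si](C)(C)CI | intermediate
9 | (4R,5S,9R,10R,11R)-9-(trimethylsilyloxy)longipina-2,7-dien-1-one | C1=CC(C)(C)[C@@H]2[C@H]3C(=O)C=C(C)[C@@H]2[C@@]3(C)[C@@H]1O[Si](C)(C)C | intermediate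
10 | (4R,5S,9R,10R,11R)-9-hydroxylongipina-2,7-dien-1-one | C1=CC(C)(C)[C@@H]2[C@H]3C(=O)C=C(C)[C@@H]2[C@@]3(C)[C@@H]1O | intermediate
11 | (4R,5S,9R,10R,11R)-9-(tert-butyldimethylsilyloxy)longipina-2,7-dien-1-one | C1=CC(C)(C)[C@@H]2[C@H]3C(=O)C=C(C)[C@@H]2[C@@]3(C)[C@@H]1O[Si](C)(C)C(C)(C)C | intermediate
12 | (4R,5S,7S,8S,9S,10R,11R)-9-(tert-butyldimethylsilyloxy)-7,8-epoxylongipin-2-en-1-one (oxirane anti to the silyloxy group) | O4[C@H]1[C@@H]4C(C)(C)[C@@H]2[C@H]3C(=O)C=C(C)[C@@H]2[C@@]3(C)[C@@H]1O[Si](C)(C)C(C)(C)C | intermediate
13 | angelic acid, (Z)-2-methylbut-2-enoic acid | C/C=C(/C)C(=O)O | starting material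
14 | (4R,5S,7S,8R,9S,10R,11R)-8-angeloyloxy-9-(tert-butyldimethylsilyloxy)-7-hydroxylongipin-2-en-1-one | C/C=C(/C)C(=O)O[C@@H]1[C@@H](O)C(C)(C)[C@@H]2[C@H]3C(=O)C=C(C)[C@@H]2[C@@]3(C)[C@@H]1O[Si](C)(C)C(C)(C)C | intermediate
15 | angelic 2,4,6-trichlorobenzoic anhydride | C/C=C(/C)C(=O)OC(=O)c1c(Cl)cc(Cl)cc1Cl | intermediate
16 | (4R,5S,7S,8R,9S,10R,11R)-7,8-bis(angeloyloxy)-9-(tert-butyldimethylsilyloxy)longipin-2-en-1-one | C/C=C(/C)C(=O)O[C@@H]1[C@@H](OC(=O)/C(C)=C\C)C(C)(C)[C@@H]2[C@H]3C(=O)C=C(C)[C@@H]2[C@@]3(C)[C@@H]1O[Si](C)(C)C(C)(C)C | intermediate
17 | (4R,5S,7S,8S,9S,10R,11R)-7,8-bis(angeloyloxy)-9-hydroxylongipin-2-en-1-one | C/C=C(/C)C(=O)O[C@@H]1[C@@H](OC(=O)/C(C)=C\C)C(C)(C)[C@@H]2[C@H]3C(=O)C=C(C)[C@@H]2[C@@]3(C)[C@@H]1O | target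

## Step count and least certain steps

Total step count: 12. Longest linear sequence: 12 steps (1 to 17); 13 is used as purchased in steps 10 and 11.

**Step 3 (key step).** The cationic intermediates may partition into the longifolene and himachalene channels, giving a sesquiterpene mixture. In vitro, 3 may also hydrolyse and the hydrophobic product may inhibit the enzyme, so turnover could be low. The fallback moves the cyclization into a production host. It sets out from 1 and returns at 4: E. coli cells expressing a farnesol kinase, an isopentenyl phosphate kinase variant that accepts farnesyl phosphate, and a synthase variant screened in vivo for product purity are fed 1; 3 is formed and consumed inside the cell, and 4 is collected in a dodecane overlay and purified on AgNO3-impregnated silica. No new compound arises.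

**Step 5.** Oxygen may be delivered to the less hindered C8 methylene or to the γ-methyl group, and at C9 it may arrive on the wrong face, because position and face both depend on how the variant binds a compact hydrocarbon-like substrate. The fallback separates the choice of position from the choice of configuration. It sets out from 5 and returns at 6. A variant selected only for C9 would give 6 mixed with its epimer (4R,5S,9S,10R,11R)-9-hydroxylongipin-2-en-1-one F1. Oxidation of the mixture with Dess–Martin periodinane converges both on (4R,5S,10R,11R)-longipin-2-ene-1,9-dione F2. A ketoreductase screened for the saturated C9 carbonyl would then reduce F2 to 6, the conjugated C1 carbonyl being less electrophilic and differently placed.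

**Step 7.** Hydrogen transfer may occur from the C10 methyl group, elimination from a C8 palladium species may go toward C9 (silyl enol ether), and conversion may stall under irradiation in the presence of the enone chromophore. The fallback gives up retention at C9 and uses a redox relay. It sets out from 6 and returns at 10. Dess–Martin oxidation gives the dione F2. Dehydrogenation with IBX (DMSO, 70 °C), possible only toward C8 because C10 is quaternary, gives (4R,5S,10R,11R)-longipina-2,7-diene-1,9-dione F3. A ketoreductase screened for the C9 carbonyl and for the required face then gives 10; a chemical hydride is not expected to distinguish the two enone carbonyls or the two faces.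

**Step 10.** Opening of an oxirane flanked by C6 and by the silyloxy-bearing C9 may be slow, and forcing conditions invite Z to E isomerization of 13, attack at C7 and acyl or silyl migration. The fallback replaces the oxirane by a more reactive cyclic sulfate. It sets out from 11 and returns at 14.
- Dihydroxylation with OsO4 (cat.) and N-methylmorpholine N-oxide, anti to the silyloxy group, would give (4R,5S,7S,8S,9S,10R,11R)-9-(tert-butyldimethylsilyloxy)-7,8-dihydroxylongipin-2-en-1-one F4.
- SOCl2 and Et3N would convert it into the 7,8-cyclic sulfite F5.
- Brief oxidation with RuCl3 (cat.) and NaIO4 at 0 °C would give the 7,8-cyclic sulfate F6.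
- Cesium angelate (from 13 and Cs2CO3) in DMF should open F6 at C8 with inversion to the cesium salt of the 8-angeloyloxy 7-sulfate monoester F7.
- Hydrolysis with catalytic H2SO4 in moist THF would then give 14.

## Further compounds

F0 | step 3 | none | none
F1 | step 5 | (4R,5S,9S,10R,11R)-9-hydroxylongipin-2-en-1-one | C1CC(C)(C)[C@@H]2[C@H]3C(=O)C=C(C)[C@@H]2[C@@]3(C)[C@H]1O
F2 | step 5 | (4R,5S,10R,11R)-longipin-2-ene-1,9-dione | C1CC(C)(C)[C@@H]2[C@H]3C(=O)C=C(C)[C@@H]2[C@@]3(C)C1=O
F3 | step 7 | (4R,5S,10R,11R)-longipina-2,7-diene-1,9-dione | C1=CC(C)(C)[C@@H]2[C@H]3C(=O)C=C(C)[C@@H]2[C@@]3(C)C1=O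
F4 | step 10 | (4R,5S,7S,8S,9S,10R,11R)-9-(tert-butyldimethylsilyloxy)-7,8-dihydroxylongipin-2-en-1-one | O[C@H]1[C@@H](O)C(C)(C)[C@@H]2[C@H]3C(=O)C=C(C)[C@@H]2[C@@]3(C)[C@@H]1O[Si](C)(C)C(C)(C)C
F5 | step 10 | 7,8-cyclic sulfite of F4 | O=S4O[C@H]1[C@@H](O4)C(C)(C)[C@@H]2[C@H]3C(=O)C=C(C)[C@@H]2[C@@]3(C)[C@@H]1O[Si](C)(C)C(C)(C)C
F6 | step 10 | 7,8-cyclic sulfate of F4 | O=S4(=O)O[C@H]1[C@@H](O4)C(C)(C)[C@@H]2[C@H]3C(=O)C=C(C)[C@@H]2[C@@]3(C)[C@@H]1O[Si](C)(C)C(C)(C)C
F7 | step 10 | cesium salt of the 7-O-sulfate of 14 | [Cs+].C/C=C(/C)C(=O)O[C@@H]1[C@@H](OS(=O)(=O)[O-])C(C)(C)[C@@H]2[C@H]3C(=O)C=C(C)[C@@H]2[C@@]3(C)[C@@H]1O[Si](C)(C)C(C)(C)C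
A1 | alternative 1 | 8,9-O-isopropylidene-7-O-methoxymethyl derivative of 7,8,9-trihydroxylongipin-2-en-1-one | CC5(C)O[C@@H]1[C@@H](OCOC)C(C)(C)[C@@H]2[C@H]3C(=O)C=C(C)[C@@H]2[C@@]3(C)[C@@H]1O5
A2 | alternative 2 | 7-methyl-2-methylene-7-[1-(tert-butyldimethylsilyloxy)prop-2-enyl]bicyclo[3.1.1]heptan-6-one | O=C2[C@H]3CCC(=C)[C@@H]2[C@@]3(C)[C@H](O[Si](C)(C)C(C)(C)C)C=C
A3 | alternative 3 | 7-(tert-butyldimethylsilyloxy)longipina-2,8-dien-5-ol (tertiary cyclobutanol) | C1[C@@H](O[Si](C)(C)C(C)(C)C)C(C)(C)[C@]2(O)[C@H]3CC=C(C)[C@@H]2[C@@]3(C)C=1
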